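A neighbour of this flask, charged with 0.013 M of solid substrate, comes back at the end; the flask itself comes first.

    solid substrate ⇌ dissolved substrate, rate k1*(cs1 - [dissolved substrate]) while solid is left; crystals form when [dissolved substrate] > cs1 (cs1 = 3.6 mM, k1 = 0.93 /s)
    dissolved substrate + reagent → target (k2 = 3.6 /M/s)
    reagent → side product (k3 = 0.015 /s)
    solid product ⇌ target, rate k4*(cs4 - [target]) while solid is left; crystals form when [target] > cs4 (cs4 = 2.1 mM, k4 = 0.81 /s)

solid substrate 0.0050 M; reagent 0.0125 M; time 20 s

- amounts and yields of target count solid product too
- given per volume of solution although it is solid: solid substrate, solid product
- at the start none of the solid substrate is in solution
- run time (flask): 20 s

* target and solid product together at 20 s, in percent of the solid substrate charged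
* the change that raises the amount of target and solid product together at 20 s, in percent of the solid substrate charged most ("none" if none brings more than 2 percentage points) (north / east / south / west / none)
* amount of target and solid product together at 20 s, in percent of the solid substrate charged, after west

- north: doubling the solubility in step 1, all else as stated
- east: doubling the dissolution coefficient of step 4, all else as stated
- south: doubling the amount of reagent, all else as stated
- west: doubling the solubility in step 4, all else as stated

What stays nearly constant here? The dissolved substrate, I reckon, while solid lasts. It fills within about 1.08 s, and the reaction with reagent drains it with a half-life of 15 s, which is longer than the filling time. So I freeze it at its solubility, 3.6 mM.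

But the reagent falls. How do you handle that? Its loss constant through both of its reactions is about 0.0280 /s, so I freeze it too, at its mid-run level of 9.45 mM. The rate constant of the target reaction times these two levels gives 0.122 mM/s. This is the plateau rate, the speed at which target forms while solid remains.

And when the solid ends? The excess over solubility is 1.40 mM, and at the plateau rate it lasts until about 12.5 s after the start, earlier than 20 s. After that, the dissolved substrate decays in a pseudo-first-order way at 0.0340 /s. That gives me 44.2%.

Which change wins? Doubled reagent reckons 70.7%. Doubled substrate solubility puts the whole charge in solution and reckons 47.5%, so south stands above north. The crystal step moves target between two forms that are counted together, so east and west leave my sum as it was.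

The forecast gave 44%, south as the best change and 44% after west, on the ground that “Step 4 only moves product between solution and crystals and nothing consumes the target”.

The flask gives 43.9%, with south best at 27 percentage points against 4.5 points for north, and 43.9% after west. The time given and the reaction of reagent to side product act together on this flask: the time is the largest single effect, for left 200 s this flask reaches 83.7%, and taking the side reaction away adds 5.6 points at 20 s. The falling level of reagent is only a part of the shortfall, 18% of what is missing: with reagent held, this flask reaches 53.9%, and the plateau rate with reagent frozen at 0.0125 M reckons 54.7%. In the neighbour flask, solid substrate still stands at 55.6%, and the plateau rate over the time after filling reckons 17.8% of its charge, where that flask reads 17.5%.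

The numbers of this flask were drawn at random within sensible limits; what happens was integrated by code.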